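Count turnovers: ask how many reagent units each lost starting material has taken.

common to all: starting material 19 mM

| flask | reagent | remark | time |
|---|---|---|---|
| beta | 0.69 equiv | run made earlier |  |
| eta | 2.2 equiv | run made earlier |  |
| birch | 0.800 equiv |  | 2.0 d |
| oak | 1.50 equiv |  | 2.0 d |
| larch | 3.00 equiv |  | 2.0 d |

| run | time / h | double product / % | starting material / % |
|---|---|---|---|
| beta | 6.00 | 0.6 | 58.0 |
| beta | 15.0 | 1.6 | 43.5 |
| beta | 30.0 | 1.7 | 37.7 |
| beta | 50.0 | 2.9 | 37.1 |
| eta | 6.00 | 5.3 | 14.5 |
| eta | 15.0 | 6.2 | 2.4 |
| eta | 30.0 | 5.3 | 0.6 |
| eta | 50.0 | 4.8 | 0.6 |

(each reading ± 0.5 percentage points)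

- "hardly changes" means that all values lie within two and a half points (for a concentration: within two and a half percent of the largest)

- amount of double product at the end, in percent of the starting material charged for birch, oak, larch, in this order
- how the row runs (falls, then rises / hardly changes / falls all the way / rises, then falls / rises all the way)

In the beta run the starting material stalls, 37.7 % and then 37.1 %. Taking the whole charge of 0.69 equiv as used, 1.10 of reagent went per equivalent of starting material lost, and that is my turnover count. Double product at 2.9 %, at one extra turn each, accounts for a count of 1.05, less than that, so I read double product as a waypoint that reagent may carry on past.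

Two extremes bracket the row. At one end the reagent is the limiting reagent: birch's 0.800 equiv stands below the count, so I put birch near beta's double product. At the other end I reckon reagent spare once the starting material is gone: by this count larch keeps 1.90 beyond what the starting material takes, more than eta's 1.10, and eta's double product readings already slip from 6.2 % to 4.8 %, against a scatter of 0.5 percentage points. Oak lies between, with 0.403 spare by the same count. So I expect a rise to oak, near eta's peak reading, and a fall to larch, below 4.8 %.

The forecast gives 3 %, 4.5 % and 6 %, so the row rises all the way, and it adds: “A fall at high excess is the main risk.” We part at oak, where I stand higher, and at larch, where I commit to that fall.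

The flask gives 3.33 %, 6.23 % and 2.92 %: the row rises, then falls.

    starting material + reagent → mono adduct (k = 11.0 L mol⁻¹ h⁻¹)
    reagent + mono adduct → double product (k = 1.20 L mol⁻¹ h⁻¹)
    reagent + double product → triple product (k = 13.0 L mol⁻¹ h⁻¹)
    reagent + double product → over-reaction product (k = 0.990 L mol⁻¹ h⁻¹)

In birch, the half-life of double product by the making of triple product alone, other concentrations as charged, is 0.15 d, short against the 2.0 d. Counted as for beta, reagent spent per starting material lost stands after 2.00 d at 1.11 in birch and 2.35 in larch, where triple product stands at 61.2 % after 2.00 d.

(The earlier runs and the new flask stem from a simulated flask from invented constants.)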